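**Plan**

- Retrosynthesis: desilylation and oxidative demethylation lead back to a 4-methoxyphenol. Its ring is cut at three C–C bonds into a propenyl(methoxy)carbene of zerovalent chromium, one CO ligand and the terminal alkyne of a C18 tetraenyne.
- Enabling feature: in the quinone ring, C2 (methyl) and C6 (chain) flank the C1 carbonyl, and C3–H and C5–H flank the C4 carbonyl. C1 is therefore the CO carbon, C2/C3 the propenyl carbons, C4 the carbene carbon and C5/C6 the alkyne carbons.
- Chain cuts: C1′–alkyne (copper-catalysed ethynylation), C2′–C1′ and C3′–CH3 (carboalumination–hydroxymethylation), C4′–C5′ (propargylation), C8′–C9′ (vinylogous aldol).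
- Forward: the chain grows from geranial toward C1′, the alkyne is attached last, and the only ring is closed on the finished chain.
- Stereochemistry: C9′ (R) comes from a catalyst-controlled vinylogous Mukaiyama aldol on the Re face of geranial. The alkene geometries come from geranial, the γ-selective aldol and syn-carboalumination.

Key step: step 12

Numbering: C1′ is the ring-bound CH2 and C15′ the terminal C(CH3)2 carbon of the chain.
Assumption 1: geranial is used as the isomerically pure (2E)-aldehyde.
Assumption 2: the (R,R)-bisphosphoramide is taken to direct the dienol ether to the Re face of the bound aldehyde. If MTPA ester analysis of 6 showed the opposite sense, the (S,S)-catalyst would be used with nothing else changed.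

**Route**

Step 1
Reactants: 1 methyl 3-methylbut-2-enoate
Product: 3 tert-butyl[(1-methoxy-3-methylbuta-1,3-dien-1-yl)oxy]dimethylsilane, via lithium dienolate 2 (not isolated)
Conditions: LiN(i-Pr)2, THF, −78 °C; TBSCl, DMPU, −78 °C → rt
Reagents that add atoms: tert-butyldimethylsilyl chloride CC(C)(C)[Si](C)(C)Cl; lithium diisopropylamide CC(C)[N-]C(C)C.[Li+] (lithium of 2 only)
Why: Kinetic γ-deprotonation of the β,β-dimethyl enoate gives the extended lithium dienolate, which is O-silylated (silyl ketene acetal formation) to the usual donor for a vinylogous Mukaiyama aldol; the ketene acetal geometry is immaterial because that carbon returns to an ester.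

Step 2
Reactants: 3 silyl dienol ether; 4 geranial, (2E)-3,7-dimethylocta-2,6-dienal
Product: 6 methyl (2E,5R,6E)-5-hydroxy-3,7,11-trimethyldodeca-2,6,10-trienoate, via trichlorosilyl ether 5 (not isolated)
Conditions: SiCl4 (1.1 equiv), (R,R)-bisphosphoramide (two cyclic phosphoramides of N,N′-dimethyl-1,1′-binaphthyl-2,2′-diamine joined by an N,N′-dimethylpentane-1,5-diamine tether, 5 mol %), i-Pr2NEt (10 mol %), CH2Cl2, −78 °C; then aq. NaHCO3
Reagents that add atoms: silicon tetrachloride Cl[Si](Cl)(Cl)Cl (trichlorosilyl group of 5 only)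
Why: In this Lewis-base-activated vinylogous Mukaiyama aldol the bisphosphoramide ionises SiCl4 to a chiral trichlorosilyl cation that binds geranial, the dienol ether attacks through its unhindered γ-carbon on the exposed Re face, which sets C9′ as R and should give the (E)-enoate, and hydrolysis of the trichlorosilyl ether frees the alcohol.

Step 3
Reactants: 6 aldol adduct
Product: 7 methyl (2E,5R,6E)-5-[(tert-butyldimethylsilyl)oxy]-3,7,11-trimethyldodeca-2,6,10-trienoate
Conditions: TBSCl, imidazole, DMF, rt
Reagents that add atoms: tert-butyldimethylsilyl chloride CC(C)(C)[Si](C)(C)Cl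
Why: Imidazole-promoted silylation of the secondary allylic alcohol masks the hydroxyl toward the later sulfonylation, organolithium, organoaluminium and Grignard reagents without touching the C–O bond at C9′.

Step 4
Reactants: 7 silyl ether ester
Product: 8 (2E,5R,6E)-5-[(tert-butyldimethylsilyl)oxy]-3,7,11-trimethyldodeca-2,6,10-trien-1-ol
Conditions: i-Bu2AlH (2.5 equiv), CH2Cl2, −78 °C; aq. KNaC4H4O6
Reagents that add atoms: none
Why: 1,2-Reduction of the conjugated ester by the aluminium hydride should give the (E)-allylic alcohol (C5′) while the silyl ether and the alkenes stay untouched.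

Step 5
Reactants: 8 allylic alcohol
Product: 10 (2E,5R,6E)-1-bromo-5-[(tert-butyldimethylsilyl)oxy]-3,7,11-trimethyldodeca-2,6,10-triene, via allylic mesylate 9 (not isolated)
Conditions: MsCl, Et3N, THF, −40 °C; LiBr, −40 → 0 °C
Reagents that add atoms: lithium bromide [Li+].[Br-]; methanesulfonyl chloride CS(=O)(=O)Cl (mesyl group of 9 only)
Why: Sulfonylation followed by SN2 displacement with bromide converts the primary allylic alcohol under non-acidic conditions, so the alkene geometry and the allylic silyl ether should be preserved; the bromide is used crude.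

Step 6
Reactants: 10 allylic bromide
Product: 11 tert-butyl(dimethyl){[(5E,8R,9E)-6,10,14-trimethyl-1-(trimethylsilyl)pentadeca-5,9,13-trien-1-yn-8-yl]oxy}silane
Conditions: 1-(trimethylsilyl)propyne, n-BuLi, THF, −78 °C; then 10, −78 → 0 °C
Reagents that add atoms: 1-(trimethylsilyl)propyne CC#C[Si](C)(C)C
Why: SN2 alkylation of the lithiated silylpropyne at its propargylic carbon by the primary allylic bromide forms C4′–C5′, the classical three-carbon homologation of isoprenoid chains, with the silyl cap keeping the reagent from reacting as an allenyl or acetylide nucleophile.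

Step 7
Reactants: 11 silylated enyne
Product: 12 tert-butyl(dimethyl){[(5E,8R,9E)-6,10,14-trimethylpentadeca-5,9,13-trien-1-yn-8-yl]oxy}silane
Conditions: K2CO3, MeOH, rt
Reagents that add atoms: none
Why: Base-catalysed methanolysis cleaves the C(sp)–Si bond selectively, since an alkyl tert-butyldimethylsilyl ether is inert to carbonate in methanol.

Step 8
Reactants: 12 terminal 1,5-enyne
Product: 15 (2E,6E,9R,10E)-9-[(tert-butyldimethylsilyl)oxy]-3,7,11,15-tetramethylhexadeca-2,6,10,14-tetraen-1-ol, via alkenyldimethylalane 13 (not isolated), via lithium alkenylaluminate 14 (not isolated)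
Conditions: Me3Al (3 equiv), Cp2ZrCl2 (0.25 equiv), CH2Cl2, 0 °C → rt; excess Me3Al removed in vacuo; n-BuLi, hexane–THF, 0 °C; (CH2O)n, rt; aq. KNaC4H4O6
Reagents that add atoms: trimethylaluminium C[Al](C)C; paraformaldehyde (as formaldehyde) C=O; n-butyllithium [Li]CCCC (butyl and lithium of 14 only)
Why: Negishi zirconium-catalysed carboalumination adds CH3 and Al syn across the alkyne with aluminium on the terminal carbon, and the derived aluminate adds to formaldehyde with retention, so the (2E)-allylic alcohol carrying the C3′ methyl and C1′ should result while the trisubstituted alkenes and the silyl ether do not react.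

Step 9
Reactants: 15 allylic alcohol
Product: 17 (2E,6E,9R,10E)-1-bromo-9-[(tert-butyldimethylsilyl)oxy]-3,7,11,15-tetramethylhexadeca-2,6,10,14-tetraene, via allylic mesylate 16 (not isolated)
Conditions: MsCl, Et3N, THF, −40 °C; LiBr, −40 → 0 °C
Reagents that add atoms: lithium bromide [Li+].[Br-]; methanesulfonyl chloride CS(=O)(=O)Cl (mesyl group of 16 only)
Why: The same sulfonylation and SN2 bromide displacement as in step 5 activates C1′ without allylic transposition or loss of the silyl ether.

Step 10
Reactants: 17 allylic bromide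
Product: 18 tert-butyl(dimethyl){[(4E,8E,11R,12E)-5,9,13,17-tetramethyloctadeca-4,8,12,16-tetraen-1-yn-11-yl]oxy}silane
Conditions: HC≡CMgBr (3 equiv), CuBr·SMe2 (10 mol %), THF, 0 → 40 °C
Reagents that add atoms: ethynylmagnesium bromide C#C[Mg]Br
Why: Copper-catalysed substitution of a primary allylic bromide by an alkynyl Grignard reagent is the standard route to 1,4-enynes, and the excess of the weakly basic acetylide should suppress both a second allylation and isomerisation of the skipped enyne.

Step 11
Reactants: 19 chromium hexacarbonyl Cr(CO)6; 20 (E)-1-bromoprop-1-ene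
Product: 23 pentacarbonyl[(2E)-1-methoxybut-2-en-1-ylidene]chromium, via (E)-prop-1-enyllithium 21 (not isolated), via lithium acylchromate 22 (not isolated)
Conditions: t-BuLi (2 equiv), Et2O, −78 °C; Cr(CO)6, Et2O, 0 °C → rt; Me3OBF4, CH2Cl2–H2O, 0 °C
Reagents that add atoms: trimethyloxonium tetrafluoroborate C[O+](C)C.F[B-](F)(F)F; tert-butyllithium [Li]C(C)(C)C (lithium of 21 and 22 only)
Why: In this Fischer carbene synthesis, halogen–lithium exchange with retention gives the alkenyllithium, which adds to a CO ligand to form the acylchromate, and O-methylation by the oxonium salt gives the methoxycarbene complex (CO)5Cr=C(OMe)CH=CHCH3; a mixture of bromide isomers would serve equally, since the propenyl geometry is lost in step 12.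

Step 12
Reactants: 18 terminal 1,4-enyne; 23 propenyl(methoxy)carbene complex (1.5 equiv)
Product: 25 2-{(2E,6E,9R,10E)-9-[(tert-butyldimethylsilyl)oxy]-3,7,11,15-tetramethylhexadeca-2,6,10,14-tetraen-1-yl}-4-methoxy-6-methylphenol, via tricarbonylchromium arene complex 24 (not isolated)
Conditions: THF (0.05 M), 50 °C, Ar; then air, Et2O, rt; filtration through silica
Reagents that add atoms: none
Why: Heating releases one CO from 23, the terminal alkyne of 18 coordinates and inserts into the chromium–carbene bond so that its CH carbon bonds to the former carbene carbon and the carbon bearing C1′ becomes the new carbene centre, and CO insertion then gives a chromium-bound dienylketene. The ring closes by 6π electrocyclisation of this ketene, its carbonyl carbon bonding to the methyl-bearing terminus of the propenyl unit, and the cyclohexadienone formed tautomerises to the hexahapto-bound 4-methoxyphenol 24, from which air releases 25. The closest known reaction type is the Dötz benzannulation of alkenyl(alkoxy)carbene complexes of zerovalent chromium with terminal alkynes, isoprenoid 1,4-enynes included. No stereocentre is formed, the propenyl geometry disappears in the aromatic ring, and C9′ and the four chain alkenes take no part. The step needs one regiochemistry (chain ortho to the hydroxyl, ring CH next to the methoxy carbon), which the terminal alkyne secures because its larger substituent is placed next to the metal and therefore next to the inserted CO. It also needs selectivity for the alkyne over the trisubstituted alkenes and the allylic silyl ether, which the neutral conditions and the inertness of isolated trisubstituted alkenes toward the carbene should provide.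

Step 13
Reactants: 25 4-methoxyphenol
Product: 26 2-{(2E,6E,9R,10E)-9-[(tert-butyldimethylsilyl)oxy]-3,7,11,15-tetramethylhexadeca-2,6,10,14-tetraen-1-yl}-6-methylcyclohexa-2,5-diene-1,4-dione
Conditions: (NH4)2Ce(NO3)6 (2.2 equiv), MeCN–H2O 3:1, 0 °C, 15 min
Reagents that add atoms: water O
Why: Oxidative demethylation by tetravalent cerium takes two electrons from the electron-rich hydroquinone monomethyl ether, water adds to the methoxy-bearing carbon of the phenoxonium ion and methanol is lost, a far easier oxidation than that of a dimethyl ether, so a short cold exposure should spare the skipped polyene (partial loss of the silyl group here would be harmless).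

Step 14
Reactants: 26 silylated quinone
Product: 27 2-[(2E,6E,9R,10E)-9-hydroxy-3,7,11,15-tetramethylhexadeca-2,6,10,14-tetraen-1-yl]-6-methylcyclohexa-2,5-diene-1,4-dione
Conditions: HF·pyridine, THF, 0 °C → rt (polypropylene vessel)
Reagents that add atoms: none
Why: Fluoride-driven Si–O cleavage under mildly acidic, non-basic conditions suits the base-sensitive quinone and leaves the C9′–O bond intact, so the R configuration is carried into the target.

**Compound list**

1 | methyl 3-methylbut-2-enoate | COC(=O)C=C(C)C | starting material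
2 | lithium 1-methoxy-3-methylbuta-1,3-dien-1-olate (not isolated) | [Li+].[O-]C(OC)=CC(C)=C | intermediate
3 | tert-butyl[(1-methoxy-3-methylbuta-1,3-dien-1-yl)oxy]dimethylsilane | C=C(C)C=C(OC)O[Si](C)(C)C(C)(C)C | intermediate
4 | geranial, (2E)-3,7-dimethylocta-2,6-dienal | CC(C)=CCC/C(C)=C/C=O | starting material
5 | methyl (2E,5R,6E)-3,7,11-trimethyl-5-[(trichlorosilyl)oxy]dodeca-2,6,10-trienoate (not isolated) | CC(C)=CCC/C(C)=C/[C@H](O[Si](Cl)(Cl)Cl)C/C(C)=C/C(=O)OC | intermediate
6 | methyl (2E,5R,6E)-5-hydroxy-3,7,11-trimethyldodeca-2,6,10-trienoate | CC(C)=CCC/C(C)=C/[C@H](O)C/C(C)=C/C(=O)OC | intermediate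
7 | methyl (2E,5R,6E)-5-[(tert-butyldimethylsilyl)oxy]-3,7,11-trimethyldodeca-2,6,10-trienoate | CC(C)=CCC/C(C)=C/[C@H](O[Si](C)(C)C(C)(C)C)C/C(C)=C/C(=O)OC | intermediate
8 | (2E,5R,6E)-5-[(tert-butyldimethylsilyl)oxy]-3,7,11-trimethyldodeca-2,6,10-trien-1-ol | CC(C)=CCC/C(C)=C/[C@H](O[Si](C)(C)C(C)(C)C)C/C(C)=C/CO | intermediate
9 | (2E,5R,6E)-5-[(tert-butyldimethylsilyl)oxy]-3,7,11-trimethyldodeca-2,6,10-trien-1-yl methanesulfonate (not isolated) | CC(C)=CCC/C(C)=C/[C@H](O[Si](C)(C)C(C)(C)C)C/C(C)=C/COS(C)(=O)=O | intermediate
10 | (2E,5R,6E)-1-bromo-5-[(tert-butyldimethylsilyl)oxy]-3,7,11-trimethyldodeca-2,6,10-triene | CC(C)=CCC/C(C)=C/[C@H](O[Si](C)(C)C(C)(C)C)C/C(C)=C/CBr | intermediate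
11 | tert-butyl(dimethyl){[(5E,8R,9E)-6,10,14-trimethyl-1-(trimethylsilyl)pentadeca-5,9,13-trien-1-yn-8-yl]oxy}silane | CC(C)=CCC/C(C)=C/[C@H](O[Si](C)(C)C(C)(C)C)C/C(C)=C/CCC#C[Si](C)(C)C | intermediate
12 | tert-butyl(dimethyl){[(5E,8R,9E)-6,10,14-trimethylpentadeca-5,9,13-trien-1-yn-8-yl]oxy}silane | CC(C)=CCC/C(C)=C/[C@H](O[Si](C)(C)C(C)(C)C)C/C(C)=C/CCC#C | intermediate
13 | (1E,5E,8R,9E)-alkenyldimethylalane from methylalumination of 12 (not isolated) | CC(C)=CCC/C(C)=C/[C@H](O[Si](C)(C)C(C)(C)C)C/C(C)=C/CC/C(C)=C/[Al](C)C | intermediate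
14 | lithium butyl(alkenyl)dimethylaluminate from 13 (not isolated) | CC(C)=CCC/C(C)=C/[C@H](O[Si](C)(C)C(C)(C)C)C/C(C)=C/CC/C(C)=C/[Al-](C)(C)CCCC.[Li+] | intermediate
15 | (2E,6E,9R,10E)-9-[(tert-butyldimethylsilyl)oxy]-3,7,11,15-tetramethylhexadeca-2,6,10,14-tetraen-1-ol | CC(C)=CCC/C(C)=C/[C@H](O[Si](C)(C)C(C)(C)C)C/C(C)=C/CC/C(C)=C/CO | intermediate
16 | (2E,6E,9R,10E)-9-[(tert-butyldimethylsilyl)oxy]-3,7,11,15-tetramethylhexadeca-2,6,10,14-tetraen-1-yl methanesulfonate (not isolated) | CC(C)=CCC/C(C)=C/[C@H](O[Si](C)(C)C(C)(C)C)C/C(C)=C/CC/C(C)=C/COS(C)(=O)=O | intermediate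
17 | (2E,6E,9R,10E)-1-bromo-9-[(tert-butyldimethylsilyl)oxy]-3,7,11,15-tetramethylhexadeca-2,6,10,14-tetraene | CC(C)=CCC/C(C)=C/[C@H](O[Si](C)(C)C(C)(C)C)C/C(C)=C/CC/C(C)=C/CBr | intermediate
18 | tert-butyl(dimethyl){[(4E,8E,11R,12E)-5,9,13,17-tetramethyloctadeca-4,8,12,16-tetraen-1-yn-11-yl]oxy}silane | CC(C)=CCC/C(C)=C/[C@H](O[Si](C)(C)C(C)(C)C)C/C(C)=C/CC/C(C)=C/CC#C | intermediate
19 | chromium hexacarbonyl Cr(CO)6 | O=C=[Cr](=C=O)(=C=O)(=C=O)(=C=O)=C=O | starting material
20 | (E)-1-bromoprop-1-ene | C/C=C/Br | starting material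
21 | (E)-prop-1-enyllithium (not isolated) | C/C=C/[Li] | intermediate
22 | lithium pentacarbonyl[(2E)-1-oxidobut-2-en-1-ylidene]chromate, Li[(CO)5Cr=C(O)CH=CHCH3] (not isolated) | [Li+].[O-]C(/C=C/C)=[Cr](=C=O)(=C=O)(=C=O)(=C=O)=C=O | intermediate
23 | pentacarbonyl[(2E)-1-methoxybut-2-en-1-ylidene]chromium, (CO)5Cr=C(OMe)CH=CHCH3 | COC(/C=C/C)=[Cr](=C=O)(=C=O)(=C=O)(=C=O)=C=O | intermediate
24 | tricarbonylchromium complex of phenol 25, Cr(CO)3 hexahapto-bound to the arene (not isolated; written as two components because the ring–metal bonding cannot be expressed) | CC(C)=CCC/C(C)=C/[C@H](O[Si](C)(C)C(C)(C)C)C/C(C)=C/CC/C(C)=C/Cc1cc(OC)cc(C)c1O.O=C=[Cr](=C=O)=C=O | intermediate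
25 | 2-{(2E,6E,9R,10E)-9-[(tert-butyldimethylsilyl)oxy]-3,7,11,15-tetramethylhexadeca-2,6,10,14-tetraen-1-yl}-4-methoxy-6-methylphenol | CC(C)=CCC/C(C)=C/[C@H](O[Si](C)(C)C(C)(C)C)C/C(C)=C/CC/C(C)=C/Cc1cc(OC)cc(C)c1O | intermediate
26 | 2-{(2E,6E,9R,10E)-9-[(tert-butyldimethylsilyl)oxy]-3,7,11,15-tetramethylhexadeca-2,6,10,14-tetraen-1-yl}-6-methylcyclohexa-2,5-diene-1,4-dione | CC(C)=CCC/C(C)=C/[C@H](O[Si](C)(C)C(C)(C)C)C/C(C)=C/CC/C(C)=C/CC1=CC(=O)C=C(C)C1=O | intermediate
27 | 2-[(2E,6E,9R,10E)-9-hydroxy-3,7,11,15-tetramethylhexadeca-2,6,10,14-tetraen-1-yl]-6-methylcyclohexa-2,5-diene-1,4-dione | CC(C)=CCC/C(C)=C/[C@H](O)C/C(C)=C/CC/C(C)=C/CC1=CC(=O)C=C(C)C1=O | target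

**Step count and risks**

Total: 14 steps. Longest linear sequence: 13 steps (steps 1–10, then 12–14); step 11 is a one-step side branch.

Steps most likely to fail:

1. Step 12 (benzannulation). The vinylcarbene and dienylketene intermediates may leak into non-phenolic channels (five-membered ring or furan formation), the alkyne may oligomerise at the metal, or the electron-rich phenol may suffer during oxidative release from chromium. The fallback gives up the annulation and joins a preformed ring to the chain. It sets out from allylic bromide 17. Commercial 4-methoxy-2-methylphenol would be brominated ortho to the hydroxyl with N-bromosuccinimide in CH2Cl2 at 0 °C to give 2-bromo-4-methoxy-6-methylphenol F1. Treatment with n-BuLi (2.2 equiv) in Et2O from −78 to 0 °C (deprotonation and bromine–lithium exchange) would give lithium 2-lithio-4-methoxy-6-methylphenolate F2. With CuBr·SMe2 this should be allylated at the aryl carbon by 17 in an SN2 sense, and aqueous NH4Cl would deliver phenol 25, where the route resumes at step 13.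

2. Step 2 (vinylogous aldol). A β,β-disubstituted enal may turn over slowly or with poor facial selectivity, and the allylic trichlorosilyl ether may ionise with erosion of configuration. The fallback sets C9′ by asymmetric propargylation and builds the C6′=C7′ alkene by carboalumination. It sets out from geranial 4. Allenylboronic acid pinacol ester, with a BINOL-derived phosphoric acid bearing 2,4,6-triisopropylphenyl groups at the 3 and 3′ positions (the enantiomer giving Re-face addition; toluene, 4 Å molecular sieves, −20 °C), should give the pinacol borate of the homopropargylic alcohol F3. Work-up hydrolyses it to (4R,5E)-6,10-dimethylundeca-5,9-dien-1-yn-4-ol F4. TBSCl and imidazole in DMF would give tert-butyl{[(4R,5E)-6,10-dimethylundeca-5,9-dien-1-yn-4-yl]oxy}dimethylsilane F5. Me3Al with Cp2ZrCl2 in CH2Cl2 would give the (E)-alkenyldimethylalane F6, n-BuLi its lithium aluminate F7, and paraformaldehyde the allylic alcohol 8, where the route resumes at step 5.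

3. Step 10 (ethynylation). The acetylide may attack the tertiary allyl terminus (SN2′), the product alkyne may be allylated a second time, or the skipped enyne may isomerise to an allene under the basic Grignard conditions. The fallback replaces the copper–Grignard substitution by a neutral Stille coupling through a π-allyl complex. It sets out from allylic bromide 17, which with tributyl(ethynyl)stannane, Pd2(dba)3 and P(2-furyl)3 (zerovalent palladium) in THF at rt to 50 °C should couple at the less hindered allyl terminus and give enyne 18 directly, where the route resumes at step 12.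

**Further compounds**

F1 | step 12 | 2-bromo-4-methoxy-6-methylphenol | COc1cc(C)c(O)c(Br)c1
F2 | step 12 | lithium 2-lithio-4-methoxy-6-methylphenolate | COc1cc(C)c(O[Li])c([Li])c1
F3 | step 2 | 2-{[(4R,5E)-6,10-dimethylundeca-5,9-dien-1-yn-4-yl]oxy}-4,4,5,5-tetramethyl-1,3,2-dioxaborolane | CC(C)=CCC/C(C)=C/[C@H](OB1OC(C)(C)C(C)(C)O1)CC#C
F4 | step 2 | (4R,5E)-6,10-dimethylundeca-5,9-dien-1-yn-4-ol | CC(C)=CCC/C(C)=C/[C@H](O)CC#C
F5 | step 2 | tert-butyl{[(4R,5E)-6,10-dimethylundeca-5,9-dien-1-yn-4-yl]oxy}dimethylsilane | CC(C)=CCC/C(C)=C/[C@H](O[Si](C)(C)C(C)(C)C)CC#C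
F6 | step 2 | (1E,4R,5E)-alkenyldimethylalane from methylalumination of F5 | CC(C)=CCC/C(C)=C/[C@H](O[Si](C)(C)C(C)(C)C)C/C(C)=C/[Al](C)C
F7 | step 2 | lithium butyl(alkenyl)dimethylaluminate from F6 | CC(C)=CCC/C(C)=C/[C@H](O[Si](C)(C)C(C)(C)C)C/C(C)=C/[Al-](C)(C)CCCC.[Li+]
F0 | step 10 | none | none
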